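**Retrosynthetic overview**
1. Gentiside I (16) ⇒ ester C–O disconnection into henicosan-1-ol (9) and 2,3-bis(benzyloxy)benzoic acid (13); the two benzyl ethers come off last by hydrogenolysis.
2. 9 ⇒ henicos-1-ene (7) by anti-Markovnikov hydration; 7 ⇒ rac-henicos-1-en-4-ol (5) by deoxygenation through tosylate 6.
3. Key C–C disconnection: the C3–C4 bond of 5, made by carbonyl allylation of octadecanal (2, from octadecan-1-ol 1) with allylmagnesium bromide (3), C18 + C3 = C21.
4. 13 ⇒ 2,3-dihydroxybenzoic acid (10) by perbenzylation and saponification.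
5. Rings: none is built; the only ring, the benzene ring, is bought with 10.

Assumption: the target has no stereocentre, so there is no enantiomer to select; the one stereocentre that appears on the way (C4 of 4, 5 and 6) is made racemic and is erased in step 4.

**Route**

Step 1
Reactants: 1 octadecan-1-ol
Product: 2 octadecanal
Conditions: 2,2,6,6-tetramethylpiperidin-1-oxyl (TEMPO, 10 mol%), PhI(OAc)2 (1.1 equiv), CH2Cl2, rt, 4 h; used promptly
Reagents that add atoms: none
Why: TEMPO-catalysed oxoammonium oxidation (Piancatelli–Margarita conditions) stops at the aldehyde in anhydrous CH2Cl2 because no aldehyde hydrate is present to be oxidised further.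

Step 2
Reactants: 2 octadecanal; 3 allylmagnesium bromide
Product: 5 rac-henicos-1-en-4-ol, via bromomagnesium henicos-1-en-4-olate 4 (not isolated)
Conditions: CH2=CHCH2MgBr (1.0 M in Et2O, 1.3 equiv), THF, 0 °C → rt, 1 h; then sat. aq NH4Cl
Reagents that add atoms: none
Why: Carbonyl allylation, in which the allyl Grignard reagent adds 1,2 to the unhindered aldehyde much faster than it enolises it and so joins the C18 and C3 fragments at C3–C4; the carbinol centre forms racemic and is removed in step 4.

Step 3
Reactants: 5 rac-henicos-1-en-4-ol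
Product: 6 rac-henicos-1-en-4-yl 4-methylbenzenesulfonate
Conditions: TsCl (1.5 equiv), Et3N (2.5 equiv), 4-(dimethylamino)pyridine (0.2 equiv), CH2Cl2, 0 °C → rt, 16 h
Reagents that add atoms: 4-methylbenzenesulfonyl chloride (TsCl), Cc1ccc(cc1)S(Cl)(=O)=O
Why: Amine-catalysed O-sulfonylation (tosylation) turns the secondary hydroxyl into a good leaving group and leaves the terminal alkene untouched.

Step 4
Reactants: 6 rac-henicos-1-en-4-yl 4-methylbenzenesulfonate
Product: 7 henicos-1-ene
Conditions: LiEt3BH (1.0 M in THF, 2.5 equiv), THF, 0 °C → rt (40 °C if slow)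
Reagents that add atoms: none
Why: SN2 hydride displacement of an acyclic secondary tosylate by lithium triethylborohydride (Super-Hydride reduction) removes the oxygen and the stereocentre, while the isolated alkene is inert to this nucleophilic hydride.

Step 5
Reactants: 7 henicos-1-ene
Product: 9 henicosan-1-ol, via 9-henicosyl-9-borabicyclo[3.3.1]nonane 8 (not isolated)
Conditions: 9-borabicyclo[3.3.1]nonane (0.5 M in THF, 1.3 equiv), THF, 0 °C → rt, 12 h; then 3 M NaOH, 30% H2O2, 0 → 50 °C
Reagents that add atoms: hydrogen peroxide, OO
Why: Brown hydroboration–oxidation, in which the bulky borane places boron on the terminal carbon (>99:1 anti-Markovnikov) and alkaline peroxide replaces boron by hydroxyl.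

Step 6
Reactants: 10 2,3-dihydroxybenzoic acid
Product: 11 benzyl 2,3-bis(benzyloxy)benzoate
Conditions: BnBr (3.6 equiv), K2CO3 (5 equiv), HCONMe2 (DMF), 60 °C, 16 h
Reagents that add atoms: benzyl bromide, BrCc1ccccc1
Why: Williamson etherification of both phenols together with carboxylate O-alkylation (SN2 on benzyl bromide) masks all three acidic OH groups in one operation.

Step 7
Reactants: 11 benzyl 2,3-bis(benzyloxy)benzoate
Product: 13 2,3-bis(benzyloxy)benzoic acid, via potassium 2,3-bis(benzyloxy)benzoate 12 (not isolated)
Conditions: KOH (5 equiv), 1,4-dioxane/H2O (2:1), 90 °C, 4 h; then 2 M HCl to pH 2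
Reagents that add atoms: potassium hydroxide, [K+].[OH-]
Why: Saponification (base-mediated acyl–oxygen ester hydrolysis) cleaves only the benzyl ester because aryl benzyl ethers are inert to hydroxide.

Step 8
Reactants: 13 2,3-bis(benzyloxy)benzoic acid; 9 henicosan-1-ol
Product: 15 henicosyl 2,3-bis(benzyloxy)benzoate, via 2,3-bis(benzyloxy)benzoyl chloride 14 (not isolated)
Conditions: (COCl)2 (1.3 equiv), HCONMe2 (cat.), CH2Cl2, 0 °C → rt, 2 h; evaporate; then 9 (0.9 equiv), Et3N (2 equiv), 4-(dimethylamino)pyridine (0.1 equiv), CH2Cl2, rt → 40 °C, 12 h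
Reagents that add atoms: none
Why: Nucleophilic acyl substitution through the acid chloride (Vilsmeier-type activation, then amine-catalysed acylation of a primary alcohol) is fast and irreversible, and the benzyl ethers tolerate both stages.

Step 9
Reactants: 15 henicosyl 2,3-bis(benzyloxy)benzoate
Product: 16 Gentiside I (henicosyl 2,3-dihydroxybenzoate)
Conditions: H2 (1 atm), Pd/C (10 wt% Pd), EtOAc/THF (1:1), rt, 8 h; filter warm through Celite under N2
Reagents that add atoms: none
Why: Catalytic hydrogenolysis of the two O-benzyl ethers frees the catechol under neutral conditions that leave the alkyl benzoate ester and the arene untouched.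

**Compound list**
1 | octadecan-1-ol | CCCCCCCCCCCCCCCCCCO | starting material
2 | octadecanal | CCCCCCCCCCCCCCCCCC=O | intermediate
3 | allylmagnesium bromide | C=CC[Mg]Br | starting material
4 | bromomagnesium henicos-1-en-4-olate (racemic) | CCCCCCCCCCCCCCCCCC(CC=C)O[Mg]Br | intermediate (not isolated)
5 | rac-henicos-1-en-4-ol | CCCCCCCCCCCCCCCCCC(O)CC=C | intermediate
6 | rac-henicos-1-en-4-yl 4-methylbenzenesulfonate | CCCCCCCCCCCCCCCCCC(CC=C)OS(=O)(=O)c1ccc(C)cc1 | intermediate
7 | henicos-1-ene | CCCCCCCCCCCCCCCCCCCC=C | intermediate
8 | 9-henicosyl-9-borabicyclo[3.3.1]nonane | CCCCCCCCCCCCCCCCCCCCCB1C2CCCC1CCC2 | intermediate (not isolated)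
9 | henicosan-1-ol | CCCCCCCCCCCCCCCCCCCCCO | intermediate
10 | 2,3-dihydroxybenzoic acid | OC(=O)c1cccc(O)c1O | starting material
11 | benzyl 2,3-bis(benzyloxy)benzoate | O=C(OCc1ccccc1)c1cccc(OCc2ccccc2)c1OCc1ccccc1 | intermediate
12 | potassium 2,3-bis(benzyloxy)benzoate | [K+].[O-]C(=O)c1cccc(OCc2ccccc2)c1OCc1ccccc1 | intermediate (not isolated)
13 | 2,3-bis(benzyloxy)benzoic acid | OC(=O)c1cccc(OCc2ccccc2)c1OCc1ccccc1 | intermediate
14 | 2,3-bis(benzyloxy)benzoyl chloride | ClC(=O)c1cccc(OCc2ccccc2)c1OCc1ccccc1 | intermediate (not isolated)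
15 | henicosyl 2,3-bis(benzyloxy)benzoate | CCCCCCCCCCCCCCCCCCCCCOC(=O)c1cccc(OCc2ccccc2)c1OCc1ccccc1 | intermediate
16 | Gentiside I, henicosyl 2,3-dihydroxybenzoate (achiral) | CCCCCCCCCCCCCCCCCCCCCOC(=O)c1cccc(O)c1O | target

**Step count and risks**
Total steps: 9. Longest linear sequence: 7 steps (steps 1, 2, 3, 4, 5, 8, 9); the acid branch (steps 6, 7) joins at step 8.

The three steps most likely to fail:

Step 4 (hydride displacement of the homoallylic secondary tosylate). The risks are E2 elimination to the conjugated henicosa-1,3-diene and S–O cleavage back to 5. The fallback sets out from 5 and comes back to the route at 7, bypassing 6. Alcohol 5 is converted with NaH, CS2 and then MeI in THF (0 °C → rt) into rac-O-(henicos-1-en-4-yl) S-methyl carbonodithioate F1. F1 is then deoxygenated by the Barton–McCombie radical chain (Bu3SnH, azobisisobutyronitrile, toluene, 110 °C) to give 7. The secondary homoallylic radical is trapped by the stannane far faster than it can rearrange through the cyclopropylcarbinyl radical.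

Step 1 (isolating octadecanal). The aldehyde can over-oxidise, form the stearyl stearate ester with unreacted alcohol, or trimerise on standing. The fallback sets out from 1 and comes back to the route at 5, so the free aldehyde is never handled. It is an iridium-catalysed transfer-hydrogenative carbonyl allylation of the alcohol itself: 1, allyl acetate (10 equiv), [Ir(cod)Cl]2 (2.5 mol%), rac-2,2'-bis(diphenylphosphino)-1,1'-binaphthyl (5 mol%), Cs2CO3 (20 mol%), 3-nitrobenzoic acid (10 mol%), THF, 100 °C, sealed tube. Aldehyde 2 exists only transiently, and the route passes through no new compound (F0).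

Step 8 (acylation of the waxy, poorly soluble C21 alcohol by an ortho-alkoxy-substituted acid chloride). The risks are incomplete conversion and hydrolysis of 14. The fallback sets out from 9 and comes back to the route at 15 with reversed polarity. Alcohol 9 is converted with MsCl and Et3N in CH2Cl2 (0 °C) into henicosyl methanesulfonate F2. F2 then O-alkylates the caesium carboxylate of 13 (Cs2CO3, HCONMe2, 60 °C) by SN2 to give 15, with no acyl activation at all.

**Further compounds**
F1 | step 4 | rac-O-(henicos-1-en-4-yl) S-methyl carbonodithioate | CCCCCCCCCCCCCCCCCC(CC=C)OC(=S)SC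
F0 | step 1 | none | none
F2 | step 8 | henicosyl methanesulfonate | CCCCCCCCCCCCCCCCCCCCCOS(C)(=O)=O
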